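**Plan**

1. Retrosynthesis: the free secondary hydroxyl is traced back to a second acetate (a meso diacetate). The tertiary C–OH bond at the ring carbon bearing the acyl group is cut to an exocyclic silyl enol ether. The two secondary ring C–O bonds are cut together to a ring diene. Last, the bond between the tridecanoyl carbonyl carbon and that ring carbon is cut, to cyclopentadienide and methyl tridecanoate.
2. Forward: no ring is closed. The five-membered ring is bought as the aromatic cyclopentadienide anion, the C13 chain is joined to it first (step 1), the ring is then oxygenated twice (steps 2 and 4) and one acetate is removed (step 5).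
3. Enabling feature: every ring carbon of the target is sp2 or oxygen-bearing and the exocyclic carbon is a ketone carbon. The cyclopentene ring plus the C=O carbon are therefore an O-trapped acylcyclopentadienide (a 6-oxyfulvene) that lacks three oxygen atoms. Without its acetyl group the target is a meso triol whose mirror plane passes through the tertiary carbinol carbon, the C=O and the midpoint of the ring C=C.
4. Stereochemistry: the cis pair of secondary C–O bonds comes from suprafacial [4+2] addition of singlet oxygen (temporary O–O bridge). The tertiary carbinol comes from epoxidation of the exocyclic enol ether on the face away from both acetoxy groups. The absolute configuration comes from lipase hydrolysis of one enantiotopic acetate of the meso diacetate.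
5. Helpers put in and removed: the O-silyl group (step 1 to step 4), the peroxide bridge (step 2), the second acetate (step 3 to step 5).

Key step: step 1

**Remarks and assumptions**

- Sodium cyclopentadienide is used as its commercial 2 M solution in THF.
- Assumption: the lipase keeps its usual preference between the two enantiotopic secondary acetates of 9 and cleaves the one on the (R)-configured carbon. This fixes the absolute configuration and is to be confirmed on the first run.
- Compounds 5–8 are racemic. Their SMILES give the relative ring configuration and leave the exocyclic C=C geometry (or the spiro-epoxide carbon) open, because its two settings are the two enantiomers.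

**Route**

Step 1
Reactants: 1 sodium cyclopentadienide; 2 methyl tridecanoate
Product: 4 tert-butyl{[1-(cyclopenta-2,4-dien-1-ylidene)tridecyl]oxy}dimethylsilane (6-dodecyl-6-silyloxyfulvene), via sodium tridecanoylcyclopentadienide 3 (not isolated)
Conditions: THF, reflux; evaporate; then TBSCl, THF–DMPU, 0 °C → rt
Reagents that add atoms: tert-butyldimethylsilyl chloride, CC(C)(C)[Si](C)(C)Cl
Why: The cyclopentadienide carbon adds to the ester carbonyl, methoxide leaves and the ring proton at the acylated carbon is lost in the same event, so the species that accumulates is the 6-oxidofulvene anion 3, whose stability drives the Claisen-type acylation and stops it after one acyl group; the oxophilic silyl chloride then caps the anion on oxygen. The closest known reaction type is the acylation of alkali-metal cyclopentadienides with esters to acylcyclopentadienides and their O-trapping to 6-oxyfulvenes, together with ordinary enolate O-silylation. No ring is closed and no stereocentre is formed: the five ring carbons arrive as the aromatic anion and the new C–C bond ends as the exocyclic C=C of a fulvene. The step needs C-acylation instead of ester enolisation (secured by the low basicity and high carbon nucleophilicity of cyclopentadienide towards an ester with an α-CH2), mono-acylation (secured by the unreactive product anion) and O- instead of ring-C-silylation (secured by the Si–O bond strength, since a ring-silylated isomer can drain to the O-silyl fulvene by silyl shift). The silyl group holds the acyl unit as its enol: this keeps the ring a symmetric cisoid diene for step 2, blocks the 1,5-hydrogen shifts of a free acylcyclopentadiene, keeps the carbonyl carbon at the ketone level and provides the handle for step 4.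

Step 2
Reactants: 4 6-dodecyl-6-silyloxyfulvene
Product: 6 rac-(1R,3S)-2-[1-(tert-butyldimethylsilyloxy)tridecylidene]cyclopent-4-ene-1,3-diol (cis-diol), via fulvene endoperoxide 5 (not isolated)
Conditions: O2, hν (Na lamp), rose bengal (cat.), thiourea, MeOH–CH2Cl2, −30 → 0 °C
Reagents that add atoms: oxygen (as singlet oxygen), O=O
Why: Singlet oxygen should add suprafacially in a [4+2] cycloaddition to the cisoid ring diene (its fastest site, ahead of ene-type attack on the exocyclic enol ether), and thiourea in the flask should cleave the O–O bridge of 5 before it rearranges, so both new C–O bonds lie on one face and the 1,3-diol is cis; 6 is chiral only through the orientation of the exocyclic C=C.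

Step 3
Reactants: 6 cis-diol
Product: 7 rac-(1R,3S)-2-[1-(tert-butyldimethylsilyloxy)tridecylidene]cyclopent-4-ene-1,3-diyl diacetate
Conditions: Ac2O, pyridine, DMAP (cat.), CH2Cl2, 0 °C
Reagents that add atoms: acetic anhydride, CC(=O)OC(C)=O
Why: Standard DMAP-catalysed acetylation of two secondary allylic alcohols under basic conditions that should leave the silyl enol ether intact; no stereocentre is touched.

Step 4
Reactants: 7 diacetate
Product: 9 (1R,2r,3S)-2-hydroxy-2-tridecanoylcyclopent-4-ene-1,3-diyl diacetate (meso; tertiary OH trans to both acetoxy groups), via silyloxy epoxide 8 (not isolated)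
Conditions: DMDO, acetone–CH2Cl2, −40 → 0 °C; then aq. HF, MeCN, 0 °C
Reagents that add atoms: dimethyldioxirane, CC1(C)OO1
Why: Rubottom oxidation: the neutral dioxirane should epoxidise only the electron-rich tetrasubstituted silyl enol ether, from the face opposite the two pseudo-axial acetoxy groups, and acid/fluoride then opens 8 at the silyloxy-bearing carbon with loss of silicon, leaving the new tertiary C–O bond trans to both acetates and the ketone carbon cis to them; both enantiomers of 7 converge on the one meso compound 9.

Step 5
Reactants: 9 meso diacetate
Product: 10 (1S,4R,5S)-4,5-dihydroxy-5-tridecanoylcyclopent-2-en-1-yl acetate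
Conditions: Burkholderia cepacia lipase, phosphate buffer pH 7–MTBE, 25 °C, stopped at one equivalent of acetate released
Reagents that add atoms: none
Why: Lipase desymmetrisation of a meso diacetate, as practised on cis-3,5-diacetoxycyclopentene: by the empirical size rule for secondary-alcohol esters (quaternary C2 as large, ring CH= as medium substituent) the enzyme should cleave the acetate on the (R)-configured carbon and leave the one on the (S)-configured carbon, which sets (1S,4R,5S); the monoacetate keeps only the slow-reacting ester, so hydrolysis should stop there.

**Compound list**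

1 | sodium cyclopentadienide | [Na+].[CH-]1C=CC=C1 | starting material
2 | methyl tridecanoate | CCCCCCCCCCCCC(=O)OC | starting material
3 | sodium 1-(cyclopenta-2,4-dien-1-ylidene)tridecan-1-olate (sodium tridecanoylcyclopentadienide) | CCCCCCCCCCCCC([O-])=C1C=CC=C1.[Na+] | intermediate
4 | tert-butyl{[1-(cyclopenta-2,4-dien-1-ylidene)tridecyl]oxy}dimethylsilane | CCCCCCCCCCCCC(O[Si](C)(C)C(C)(C)C)=C1C=CC=C1 | intermediate
5 | rac-tert-butyl{[1-(2,3-dioxabicyclo[2.2.1]hept-5-en-7-ylidene)tridecyl]oxy}dimethylsilane | CCCCCCCCCCCCC(O[Si](C)(C)C(C)(C)C)=C1[C@H]2C=C[C@@H]1OO2 | intermediate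
6 | rac-(1R,3S)-2-[1-(tert-butyldimethylsilyloxy)tridecylidene]cyclopent-4-ene-1,3-diol | CCCCCCCCCCCCC(O[Si](C)(C)C(C)(C)C)=C1[C@H](O)C=C[C@@H]1O | intermediate
7 | rac-(1R,3S)-2-[1-(tert-butyldimethylsilyloxy)tridecylidene]cyclopent-4-ene-1,3-diyl diacetate | CCCCCCCCCCCCC(O[Si](C)(C)C(C)(C)C)=C1[C@H](OC(C)=O)C=C[C@@H]1OC(C)=O | intermediate
8 | rac-2-(tert-butyldimethylsilyloxy)-2-dodecyl-1-oxaspiro[2.4]hept-5-ene-4,7-diyl diacetate (epoxide oxygen trans to both acetoxy groups) | CCCCCCCCCCCCC1(O[Si](C)(C)C(C)(C)C)O[C@]12[C@H](OC(C)=O)C=C[C@@H]2OC(C)=O | intermediate
9 | (1R,2r,3S)-2-hydroxy-2-tridecanoylcyclopent-4-ene-1,3-diyl diacetate (meso) | CCCCCCCCCCCCC(=O)[C@]1(O)[C@H](OC(C)=O)C=C[C@@H]1OC(C)=O | intermediate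
10 | (1S,4R,5S)-4,5-dihydroxy-5-tridecanoylcyclopent-2-en-1-yl acetate | CCCCCCCCCCCCC(=O)[C@]1(O)[C@H](O)C=C[C@@H]1OC(C)=O | target

**Step count**

Total steps: 5. Longest linear sequence: 5.

**Steps most likely to fail**

1. Step 2. Singlet oxygen may attack the exocyclic silyl enol ether (silyl-ene or [2+2] pathway) instead of the ring diene. The peroxide bridge may open, pushed by the enol ether oxygen, before it is reduced. The silyl group may also be lost from the vinylogous hemiacetal diol, followed by elimination. The fallback avoids an enol ether during photooxygenation and sets out from 1. Compound 1 is neutralised with one equivalent of acetic acid to cyclopentadiene F1. F1 is condensed with commercial tridecanal (CCCCCCCCCCCCC=O) in a pyrrolidine-mediated fulvene condensation in MeOH to 6-dodecylfulvene F2. Photooxygenation with thiourea in the flask should give, through the endoperoxide F3, the racemic cis-diol 2-tridecylidenecyclopent-4-ene-1,3-diol F4. Acetylation (Ac2O, pyridine) gives the diacetate F5. Catalytic OsO4/NMO should dihydroxylate the exocyclic trisubstituted alkene from the face away from the acetates to the vicinal diol F6; a 1:1 mixture of (DHQD)2PHAL and (DHQ)2PHAL can be added to favour it over the ring cis-alkene. Parikh–Doering oxidation of the secondary alcohol (SO3·pyridine, DMSO, iPr2NEt) then rejoins the route at 9.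

2. Step 4. An allylic acetate may ionise, pushed by the silyl enol ether (vinylogous acylal), under the oxidant or during the acid stage. The ring alkene may also compete, or facial control may erode. The fallback replaces the epoxidation by an ene reaction under neutral conditions at low temperature and sets out from 7. Photooxygenation (O2, hν, tetraphenylporphyrin, CH2Cl2, −78 °C) should place O2 on the ring carbon from the face away from the acetates with silyl transfer to the peroxide, giving the α-silylperoxy ketone F7. Triphenylphosphine removes one oxygen to give the α-silyloxy ketone F8. Aqueous HF in MeCN then cleaves the silyl ether and rejoins the route at 9.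

3. Step 5. The enzyme may not accept the crowded diacetate, or may discriminate the enantiotopic acetates poorly or in the opposite sense. Acetyl migration between the cis-1,3 oxygens in water would erode the enantiomeric purity. The fallback uses reagent control in an organic solvent and sets out from 9. Brief methanolysis (K2CO3 cat., MeOH, 0 °C) gives the meso triol 1-(1,2,5-trihydroxycyclopent-3-en-1-yl)tridecan-1-one F9 (secondary hydroxyls cis to each other and trans to the tertiary one). One secondary hydroxyl is then acetylated with Ac2O under a chiral acyl-transfer catalyst (planar-chiral DMAP or a benzotetramisole-type isothiourea). Both catalyst enantiomers are available, and the one that acetylates the (S)-configured carbinol carbon is chosen, which gives 10.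

**Further compounds**

F1 | step 2 | cyclopentadiene | C1=CC=CC1
F2 | step 2 | 6-dodecylfulvene (5-tridecylidenecyclopenta-1,3-diene) | CCCCCCCCCCCCC=C1C=CC=C1
F3 | step 2 | rac-7-tridecylidene-2,3-dioxabicyclo[2.2.1]hept-5-ene | CCCCCCCCCCCCC=C1[C@H]2C=C[C@@H]1OO2
F4 | step 2 | rac-(1R,3S)-2-tridecylidenecyclopent-4-ene-1,3-diol | CCCCCCCCCCCCC=C1[C@H](O)C=C[C@@H]1O
F5 | step 2 | rac-(1R,3S)-2-tridecylidenecyclopent-4-ene-1,3-diyl diacetate | CCCCCCCCCCCCC=C1[C@H](OC(C)=O)C=C[C@@H]1OC(C)=O
F6 | step 2 | rac-2-hydroxy-2-(1-hydroxytridecyl)cyclopent-4-ene-1,3-diyl diacetate (tertiary OH trans to both acetoxy groups) | CCCCCCCCCCCCC(O)[C@]1(O)[C@H](OC(C)=O)C=C[C@@H]1OC(C)=O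
F7 | step 4 | (1R,2r,3S)-2-(tert-butyldimethylsilylperoxy)-2-tridecanoylcyclopent-4-ene-1,3-diyl diacetate | CCCCCCCCCCCCC(=O)[C@]1(OO[Si](C)(C)C(C)(C)C)[C@H](OC(C)=O)C=C[C@@H]1OC(C)=O
F8 | step 4 | (1R,2r,3S)-2-(tert-butyldimethylsilyloxy)-2-tridecanoylcyclopent-4-ene-1,3-diyl diacetate | CCCCCCCCCCCCC(=O)[C@]1(O[Si](C)(C)C(C)(C)C)[C@H](OC(C)=O)C=C[C@@H]1OC(C)=O
F9 | step 5 | meso-1-(1,2,5-trihydroxycyclopent-3-en-1-yl)tridecan-1-one | CCCCCCCCCCCCC(=O)[C@]1(O)[C@H](O)C=C[C@@H]1O
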